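We start from amounts: 0.800 M of substrate against 0.0240 M of free catalyst in the ash run. The cedar run doubles that catalyst, yet at 7.6 h its substrate reads 0.204 M against 0.231 M in ash.

| flask | substrate | free catalyst | target | time |
|---|---|---|---|---|
| ash | 0.800 M | 0.0240 M |  |  |
| elm | 0.480 M | 0.0240 M |  |  |
| cedar | 0.800 M | 0.0480 M |  |  |
| alder | 0.800 M | 0.0240 M | 0.240 M |  |
| maple | 0.800 M | 0.0240 M |  | 19 h |

| ash run: time / h | ash run: [substrate] / M | elm run: time / h | elm run: [substrate] / M | cedar run: time / h | cedar run: [substrate] / M | alder run: time / h | alder run: [substrate] / M |
|---|---|---|---|---|---|---|---|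
| 1.3 | 0.550 | 1.3 | 0.368 | 1.3 | 0.512 | 1.3 | 0.559 |
| 2.5 | 0.431 | 2.5 | 0.307 | 2.5 | 0.386 | 2.5 | 0.430 |
| 3.8 | 0.350 | 3.8 | 0.263 | 3.8 | 0.302 | 3.8 | 0.354 |
| 5.1 | 0.288 | 5.1 | 0.239 | 5.1 | 0.261 | 5.1 | 0.295 |
| 6.3 | 0.258 | 6.3 | 0.212 | 6.3 | 0.223 | 6.3 | 0.262 |
| 7.6 | 0.231 | 7.6 | 0.198 | 7.6 | 0.204 | 7.6 | 0.231 |

(standard deviation of a reading: 0.004 M)

- Overall: substrate -> target, with free catalyst as catalyst.
- Constant volume, constant temperature.
- Readings of a species count what is bound in complexes too.
- An order is taken over about fifteen percent of the charge, up and down.

- reaction order in [free catalyst] at the outset, round the charge of the ash run, defined at two percent of the substrate turned into target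
- reaction order in [substrate] at the outset, round the charge of the ash run, defined at two percent of the substrate turned into target (one fixed amount of target, the same in the runs compared)
- substrate in the maple run at 19 h, as a share of the substrate charged

We fold this into one number. On a plot of 1/c(substrate) against time, a catalyst-free second-order loss adds the same climb in the same time to both flasks. So the cedar climb over the ash climb is one if the catalyst does nothing and two if it carries the whole fall. Taking the catalyst's part as proportional to its charge, we subtract one:

climb in ash = 3.08 /M, climb in cedar = 3.65 /M

φ = climb in cedar / climb in ash − one = 0.186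

This φ is the catalyst share: the part of the ash climb that scales with free catalyst. On these readings the other 81.4% does not scale with it, so we take the fall of substrate as a poor gauge of the step that makes target. We commit to an order near one in free catalyst, as assumed, and give no figure for substrate.

Is one number enough for the maple run, which has the ash charge? The cedar-ash gap reads 0.454 /M at 3.8 h and 0.573 /M at 7.6 h, so it widens slowly. As an approximation we let the catalyst part stop there and continue with the catalyst-free slope:

slope = (one − φ) × climb in ash / time = 0.330 /M/h

1/c(substrate) at 19 h = 8.09 /M, which is 15.5% of the charge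

The forecast gave 0.35 in catalyst, 1.9 in substrate and 16% for maple, and it read the weak catalyst effect thus: “suggests an off-cycle catalyst aggregate”; on the catalyst order we differ.

The flask gives 1.0 in free catalyst, 0.91 in substrate and 15.7% for maple.

    free catalyst + substrate ⇌ catalyst-substrate complex, settled at all times (3.630 /M)
    catalyst-substrate complex + substrate ⇌ doubly bound catalyst, settled at all times (1.080 /M)
    doubly bound catalyst → target + catalyst-substrate complex (8.136 /h)
    free catalyst → spent catalyst (0.8496 /h)
    2 substrate → homo dimer (0.1573 /M/h)

At the same amount of target, the cedar run makes it twice as fast as ash, the ratio our scale gives to a change carried by the catalyst. Substrate in the maple run ends low because of the loss of two substrate to homo dimer: the run keeps 15.7% with that step. Take the step away and our estimate puts only the catalyst part of the ash climb, φ of it and held at its 7.6 h value, on the charge, which keeps 68.6%; the simulated maple run without homo dimer keeps 59.6% at 19 h.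

(The earlier runs and the new flask were generated by integration on assumed constants; noise was put on by code.)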